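1. I started from the product, counted in percent of the substrate charged, and asked which charge pays for it.

| flask | substrate | solid reagent | temperature | remark | time |
|---|---|---|---|---|---|
| dawn | 0.062 M | 1.3 equiv | −5 °C | run made earlier |  |
| midnight | 0.062 M | 2.1 equiv | 25 °C | run made earlier |  |
| dusk | 0.093 M | 0.95 equiv | −5 °C | run made earlier |  |
| maple | 0.062 M | 0.950 equiv | 25 °C |  | 12 min |
| cedar | 0.062 M | 0.950 equiv | 0 °C |  | 12 min |
| alder | 0.062 M | 0.950 equiv | 50 °C |  | 12 min |

- dawn (time / min: product / %): 6.00: 0; 20.0: 0; 40.0: 0; 50.0: 0
- midnight (time / min: product / %): 1.50: 1; 4.00: 3; 8.00: 10; 12.0: 18
- dusk (time / min: product / %): 4.00: 2; 8.00: 0; 20.0: 2; 50.0: 0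

(each reading ± 2 percentage points)

* which flask leads in amount of product, in percent of the substrate charged ("all alike" within 1.5 percentage points) (maple / cedar / alder / all alike)
* how much product is there at the end, in percent of the substrate charged: maple
* how much product is there at the end, in percent of the substrate charged: cedar
* how much product is there at the end, in percent of the substrate charged: alder

- given per volume of solution although it is solid: solid reagent
- the numbers in the tables scatter by 2 percentage points (one standard deviation)
- at the start none of the solid reagent is in solution

2. In maple, cedar and alder, c(solid reagent), counted as charged, is 0.0589 M, less than c(substrate) at 0.062 M, so I took the solid reagent as the limiting reagent. I assumed that one unit of it makes one unit of product and named the reagent ceiling, 95.0 %: the charged equivalents of solid reagent read as a percent of the substrate.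

3. My first extreme for alder lost no reagent and stood at the ceiling, 95.0 %.

4. My second extreme for alder gained nothing from heat or from a smaller loading, and stood at the last midnight reading, 18 %.

5. I expected the real alder above the second extreme, since no reading at −5 °C exceeded 2 percentage points, while midnight at 25 °C was still rising; that was a judgement and no bound, because alder was charged with less solid reagent than midnight. It could lie below the first, since the readings show product and not what else became of the reagent. Midnight reached 0.0857 of its own ceiling by 12.0 min. I committed to the middle for alder, 56.5 %, and to alder leading.

6. The forecast also put alder first, with 10 % for maple, 0.5 % for cedar and 75 % for alder, higher than my middle. Of alder it said: “It should therefore run far along”.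

7. The flasks gave 16.2 % in maple, 0.260 % in cedar and 26.7 % in alder, which led.

    substrate + coupling partner ⇌ intermediate (K = 25.0 /M, k = 2.27 /M/min, Ea = 51.0 kJ/mol, ΔH = 7.00 kJ/mol)
    intermediate → product (k = 0.0884 /min, Ea = 87.0 kJ/mol)
    coupling partner ⇌ dormant form (K = 0.580, k = 0.0206 /min, Ea = 100 kJ/mol, ΔH = −65.0 kJ/mol)
    solid reagent ⇌ coupling partner, rate k4*(cs4 - [coupling partner]) while solid is left; crystals form when [coupling partner] > cs4 (solubility = 35.0 mM, k = 3.92 /min)
    coupling partner → decomposed reagent (k = 0.103 /min, Ea = 78.0 kJ/mol)
    (constants at 25 °C)

8. Alder's product stood under both my 56.5 % and the forecast's 75 %. At 0.345 min in alder, the coupling partner went to decomposed reagent 1.8 times as fast as it joined the substrate in the forward step to intermediate. Alder ended with 0.0423 M of decomposed reagent, and its product was 0.281 of the ceiling. The neighbour flask with 3.80 equiv of solid reagent has a ceiling of 380 %, above the substrate's own 100 %. It gave 74.6 % of product, 0.196 of that ceiling, beside 0.189 M of decomposed reagent.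

The runs come from a simulation from invented constants, and the scatter is random.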